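## Structural features

The target is a diaryl ether: two benzene rings joined only through the oxygen between A2 and B6. It has no stereocentre, so no stereocentres stand next to each other. Ring A carries five contiguous substituents (A1 CO2CH3, A2 O‑aryl, A3 OCH3, A4 Cl, A5 OH; A6 is H). Ring B carries four (B1 CO2H, B2 OH, B4 CH3, B6 O‑aryl). The ether oxygen has three ortho neighbours (the A1 ester, the A3 methoxy, the B1 carboxyl), and the two carboxyl groups must end differently, as a methyl ester on ring A and a free acid on ring B. The fragile groups are the ring B salicylic acid (decarboxylation, acetal formation with aldehydes), the two electron-rich phenols (oxidation, C‑alkylation by cations), the aryl chloride (hydrogenolysis) and the methyl ester (hydrolysis). The real difficulty is the tri-ortho-substituted ether bond together with the regiochemistry of five different groups on ring A. The key step uses the fact that B1 to B4, with carboxyl, hydroxyl and methyl, are C3 to C6 of a 3‑carboxy‑4‑hydroxy‑6‑methyl‑2‑pyrone. Only B5 and B6 are then missing, and they can come from an ethynyl group already bonded to the A2 oxygen, so the crowded O–B6 bond is made at an sp carbon before ring B exists.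

## Logic of the disconnections

20 ⇒ 19 ⇒ 18. The last bond cut is the O–C(CH3)3 bond of the B1 ester; before it, the O–acyl bond at B2 and the O–Si bond at A5. The ring B acid is released by acid rather than hydroxide so that the A1 methyl ester is never exposed to hydrolysis. The base step runs in methanol, where the A1 ester can only exchange with itself. The gain is that 18 has no free OH or CO2H. The forward demand is methanolysis (not hydrolysis) in step 9 and a cation trap in step 10.

18 ⇒ 16 + 11 (through 17). The B4–B5 and B1–B6 bonds are cut, which dissolves ring B into a pyrone and a two-carbon alkyne. The hindered ether bond then never has to be formed at an aromatic carbon. 16 supplies B1 to B4 with all three substituents at the right oxidation level, and loss of CO2 aromatises without any elimination that could expel the aryloxy group. The forward step must be regioselective and must be faster than thermal loss of 11.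

11 ⇒ 8 ⇒ 6 + 7. The alkyne is taken back to a vinyl ether (two C–H bonds, through 9 and 10), and the O–C(vinyl) bond is then cut. The A1 ester rules out organolithium routes to alkynyl ethers; vinyl transfer and bromination–dehydrobromination tolerate it. The demand is a strong, non-nucleophilic base at low temperature and a vinyl donor that accepts a hindered, chelated phenol.

6 ⇒ 5 ⇒ 2 ⇒ 1. The O–Si bond at A5 is cut, then the A2–O bond together with the ester C–O bond, then the A3 O–CH3 bond. In 2 the only free phenol is at A5 and its para position is A2, so an oxidant that attacks para to a phenoxide puts the new oxygen exactly between carboxyl and methoxy. 1 is symmetric and already carries the chlorine. The demands are a statistical monomethylation (with recycling of 1) and, after oxidation, discrimination between the chelated A2 hydroxyl and the free A5 hydroxyl of 5.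

16 ⇒ 15 ⇒ 12 + 13. The O–acyl bond is cut, then the B1–B2 bond (malonate carbon to acyl carbon) and the lactone O–C(=O) bond. 12 carries one ethyl and one tert-butyl ester so that ring closure expels ethoxide and leaves the tert-butyl ester at B1. The demand is a mild acidic work-up, because the tert-butyl ester sits on a vinylogous acid.

## Other disconnections considered

Alternative 1: Cut the B1–B2 and B5–B6 bonds (Danheiser benzannulation). Heating 3‑methylcyclobut‑2‑en‑1‑one A2 with the internal ring A alkynyl ether A3 should open A2, add it across the alkyne and, after a second four-electron ring opening and a six-electron closure, give the phenol A1.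
- In favour: alkynyl ethers are the standard partners of this benzannulation. The regiochemistry is dependable, and B2 arrives as a free hydroxyl.
- Against: B1 arrives as a protected CH2OH. Desilylation and two oxidations on an electron-rich resorcinol ring must follow, with the phenol protected against chlorination in the NaClO2 step, and then the acetal must be removed. The carbon substituent on the alkyne of A3 cannot come from the vinyl ether route and is normally attached through a lithium acetylide, which the A1 ester does not tolerate. A2 is volatile and needs several steps.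
- Comparison: both plans grow ring B on the A2 oxygen from a thermally sensitive alkynyl ether (equal). Alternative 1 has the better precedent for this alkyne class and runs at a similar or lower temperature (better). The chosen plan delivers B1 as a carboxyl in the tert-butyl form that distinguishes the two carboxyl groups, and needs two steps after the key step against about five.

Alternative 2: Cut the A1–A2 and A5–A6 bonds (ring A by Diels–Alder). The diene A5, already bonded to the ring B oxygen, would add to methyl (E)‑3‑nitroacrylate A6 and aromatise by loss of nitrite and then methoxide to give A4.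
- In favour: no alkynyl ether is needed. The nitro group fixes the orientation. All five ring A substituents are placed in one step. A4 needs only one acid step to reach 20, which is better than the chosen plan.
- Against: A5 is a chloro-substituted, tetra-heteroatom diene with a mixed silyl ketene acetal end. It is hydrolytically labile, its double-bond geometry is hard to control, and its preparation is long and without close precedent. In the aromatisation the aryloxy group at A2 is itself a possible leaving group, which is exactly the risk that CO2 extrusion avoids.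
- Comparison: the ether bond is again made before the ring (equal). The mechanism depends on the order of two eliminations, whereas the chosen plan has none. Step economy is better after the key step and clearly worse before it.

Alternative 3: Cut the O–B6 and B1–carboxyl bonds (three-component coupling). CsF would release the aryne A10 from the silyl triflate A8; the potassium phenoxide A9 would add at B6 and the B1 aryl anion would be trapped by carbon dioxide to give A7.
- In favour: it is the most convergent plan and builds no ring. The aryne is reactive enough for a hindered phenoxide. The alkoxy group directs the nucleophile to the distal carbon. One acid step finishes the synthesis.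
- Against: the B1 anion sits within reach of the A1 methyl ester, and intramolecular acyl substitution to a xanthone-type ring is the usual fate of salicylate–aryne adducts. Proton capture also competes with carboxylation, and A8 needs a multistep preparation.
- Comparison: step count is equal or slightly better and the endgame is shorter (better). The competing ring closure is built into the structure, while the chosen plan has no carbanion near the A1 ester.

Key step: step 8

Assumption: 1, 7, 12 and 13 are taken as catalogue chemicals (13 is a toxic lachrymator, handled cold under nitrogen); the chiral intermediates 9 and 17 are racemic and the target is achiral.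

## Route

Step 1
Reactants: 1 4‑chloro‑3,5‑dihydroxybenzoic acid
Product: 2 4‑chloro‑3‑hydroxy‑5‑methoxybenzoic acid
Conditions: NaOH (3 equiv), H2O, N2, 0 °C; Me2SO4 (1.0 equiv), 0 °C → rt; 60 °C, 30 min; HCl to pH 2
Reagents that add atoms: dimethyl sulfate, COS(=O)(=O)OC
Why: Williamson O‑methylation of a phenoxide in water, where the carboxylate is not alkylated and any ester is saponified on warming; 1 is symmetric, so one equivalent of reagent should give a statistical mixture from which 2 is separated and unchanged 1 is recycled.

Step 2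
Reactants: 2 4‑chloro‑3‑hydroxy‑5‑methoxybenzoic acid
Product: 5 methyl 4‑chloro‑2,5‑dihydroxy‑3‑methoxybenzoate, via aryl sulfate 3 (not isolated), via dihydroxy acid 4 (not isolated)
Conditions: K2S2O8 (1.1 equiv), NaOH (5 equiv), H2O, 5 → 20 °C, 36 h; Na2SO3; HCl to pH 3, EtOAc wash (recovers 2); aq. HCl, 80 °C, 1 h; evaporate; MeOH, H2SO4 (cat.), reflux
Reagents that add atoms: potassium peroxodisulfate, [K+].[K+].[O-]S(=O)(=O)OOS(=O)(=O)[O-]; methanol, CO
Why: Elbs persulfate oxidation: the phenoxide of 2 attacks a peroxide oxygen through its para carbon, which lies between carboxylate and methoxy (as 3‑hydroxybenzoic acid gives gentisic acid); acid then hydrolyses sulfate 3 and Fischer esterification of 4 follows. The esterification is placed after the oxidation because the alkaline medium would saponify an ester made earlier.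

Step 3
Reactants: 5 methyl 4‑chloro‑2,5‑dihydroxy‑3‑methoxybenzoate
Product: 6 methyl 5‑[(tert‑butyldimethylsilyl)oxy]‑4‑chloro‑2‑hydroxy‑3‑methoxybenzoate
Conditions: TBSCl (1.05 equiv), imidazole (2.2 equiv), DMF, 0 °C
Reagents that add atoms: tert‑butyldimethylsilyl chloride, CC(C)(C)[Si](C)(C)Cl
Why: Selective silylation of the free A5 hydroxyl; the A2 hydroxyl is hydrogen-bonded to the ester carbonyl and flanked by methoxy. A silyl ether is preferred to a methoxymethyl ether because it leaves together with the pivalate in step 9 and releases no formaldehyde equivalent next to the salicylic acid in the final acid step.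

Step 4
Reactants: 6 methyl 5‑[(tert‑butyldimethylsilyl)oxy]‑4‑chloro‑2‑hydroxy‑3‑methoxybenzoate; 7 vinyl acetate
Product: 8 methyl 5‑[(tert‑butyldimethylsilyl)oxy]‑4‑chloro‑2‑(ethenyloxy)‑3‑methoxybenzoate
Conditions: [Ir(cod)Cl]2 (2 mol %), Na2CO3 (1.0 equiv), 7 (4 equiv), toluene, 100 °C
Reagents that add atoms: none
Why: Iridium-catalysed transfer vinylation of a phenol by vinyl acetate (addition of the iridium aryloxide across the vinyl ester, then β‑acetate elimination). Steps 4 and 5 are chosen over copper-mediated O‑alkynylation with a bromoalkyne, which is established for amides but not for phenols, and over organolithium routes to alkynyl ethers, which the methyl ester excludes.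

Step 5
Reactants: 8 methyl 5‑[(tert‑butyldimethylsilyl)oxy]‑4‑chloro‑2‑(ethenyloxy)‑3‑methoxybenzoate
Product: 11 methyl 5‑[(tert‑butyldimethylsilyl)oxy]‑4‑chloro‑2‑(ethynyloxy)‑3‑methoxybenzoate, via dibromide 9 (not isolated), via bromovinyl ether 10 (not isolated)
Conditions: Br2 (1.0 equiv), Et2O, −78 °C; KN(SiMe3)2 (3.3 equiv), THF, −78 → −30 °C; pH 7 phosphate buffer; chromatography on Et3N-deactivated silica, store cold
Reagents that add atoms: none
Why: Classical route to aryloxyacetylenes: bromine adds to the electron-rich vinyl ether far faster than to the ring at −78 °C, and two dehydrobrominations follow, the second an anti elimination from the Z bromovinyl ether 10 that 1,2‑dibromoethyl ethers normally give. The hindered amide base has no reason to attack the methyl ester or the silyl ether at this temperature.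

Step 6
Reactants: 12 tert‑butyl ethyl malonate; 13 diketene
Product: 15 tert‑butyl 4‑hydroxy‑6‑methyl‑2‑oxo‑2H‑pyran‑3‑carboxylate, via acylmalonate 14 (not isolated)
Conditions: NaH (2.2 equiv), THF, 0 °C; 13 (1.1 equiv), 0 °C → rt, then 50 °C; cold 0.5 M HCl to pH 3
Reagents that add atoms: none
Why: C‑Acetoacetylation of the malonate enolate by ring opening of diketene at its acyl carbon, then lactonisation of the ketone enolate oxygen onto an ester. The mixed ester is used because this closure must expel an alkoxide: ethoxide leaves readily, tert-butoxide does not, so the tert-butyl ester stays at C3.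

Step 7
Reactants: 15 tert‑butyl 4‑hydroxy‑6‑methyl‑2‑oxo‑2H‑pyran‑3‑carboxylate
Product: 16 tert‑butyl 6‑methyl‑2‑oxo‑4‑(pivaloyloxy)‑2H‑pyran‑3‑carboxylate
Conditions: t‑BuCOCl (1.1 equiv), Et3N (1.3 equiv), CH2Cl2, 0 °C
Reagents that add atoms: pivaloyl chloride, CC(C)(C)C(Cl)=O
Why: O‑Acylation of the vinylogous acid at its 4‑oxygen; C3 is blocked, so no C‑acyl product can form, and the acyloxy group makes the pyrone more electron-poor than the free or alkylated hydroxyl would.

Step 8
Reactants: 16 tert‑butyl 6‑methyl‑2‑oxo‑4‑(pivaloyloxy)‑2H‑pyran‑3‑carboxylate; 11 methyl 5‑[(tert‑butyldimethylsilyl)oxy]‑4‑chloro‑2‑(ethynyloxy)‑3‑methoxybenzoate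
Product: 18 tert‑butyl 2‑{4‑[(tert‑butyldimethylsilyl)oxy]‑3‑chloro‑2‑methoxy‑6‑(methoxycarbonyl)phenoxy}‑4‑methyl‑6‑(pivaloyloxy)benzoate, via bicyclic lactone 17 (not isolated)
Conditions: 16 (2 equiv), 11 (1 equiv), toluene (1 M), BHT (cat.), 4 Å MS, sealed tube, 110 °C (xylene, 130 °C if slow)
Reagents that add atoms: none
Why: Inverse-electron-demand Diels–Alder reaction followed by retro-Diels–Alder loss of CO2. The 2‑pyrone 16 is the electron-poor diene (lactone carbonyl, C3 ester and 4‑acyloxy group lower its LUMO) and 11 is the electron-rich dienophile (the aryloxy oxygen raises the alkyne HOMO and polarises it towards the unsubstituted carbon). Bond formation is asynchronous: the unsubstituted alkyne carbon attacks pyrone C6, the terminus conjugated with both carbonyl groups, and the oxygen-bearing carbon then closes on C3, giving the bridged 2‑oxabicyclo[2.2.2]octadienone 17 by a [4+2] closure (new bonds B4–B5 and B1–B6). 17 should not persist: cycloreversion expels CO2 and leaves the benzene ring B of 18, so aromatisation needs no elimination in which the aryloxy group could leave. The closest known reactions are the cycloadditions of 3‑alkoxycarbonyl‑2‑pyrones with ketene acetals, enol ethers and ynamines, which give benzoates with the donor group ortho to the ester; an aryl alkynyl ether is a further member of the same dienophile class. No stereocentre is formed in 18 (the two bridgehead centres of 17 vanish with CO2). The step needs regioselectivity, secured by the matching polarisation of the two partners, and it needs 11 to add faster than it decomposes: the A1 ester and A3 methoxy block both ortho positions against sigmatropic shift, the pivalate and tert-butyl ester are inert at this temperature, and the medium is kept dry and acid-free.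

Step 9
Reactants: 18 tert‑butyl 2‑{4‑[(tert‑butyldimethylsilyl)oxy]‑3‑chloro‑2‑methoxy‑6‑(methoxycarbonyl)phenoxy}‑4‑methyl‑6‑(pivaloyloxy)benzoate
Product: 19 tert‑butyl 2‑[3‑chloro‑4‑hydroxy‑2‑methoxy‑6‑(methoxycarbonyl)phenoxy]‑6‑hydroxy‑4‑methylbenzoate
Conditions: K2CO3 (2.5 equiv), MeOH, rt → 40 °C; aq. NH4Cl
Reagents that add atoms: none
Why: Base-mediated methanolysis cleaves the aryl pivalate (transesterification) and the aryl silyl ether in one operation; the A1 methyl ester can only exchange with methanol itself and the tert-butyl ester is inert to methoxide.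

Step 10
Reactants: 19 tert‑butyl 2‑[3‑chloro‑4‑hydroxy‑2‑methoxy‑6‑(methoxycarbonyl)phenoxy]‑6‑hydroxy‑4‑methylbenzoate
Product: 20 2‑[3‑chloro‑4‑hydroxy‑2‑methoxy‑6‑(methoxycarbonyl)phenoxy]‑6‑hydroxy‑4‑methylbenzoic acid
Conditions: CF3CO2H/CH2Cl2 (1:4), Et3SiH (3 equiv), 0 °C → rt
Reagents that add atoms: none
Why: Acidolysis of the tert-butyl ester by alkyl–oxygen cleavage leaves the methyl ester, the ether and the chloride untouched; the silane reduces the tert-butyl cation before it can alkylate the electron-rich ring B.

## Compound list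

1 | 4‑chloro‑3,5‑dihydroxybenzoic acid | OC(=O)c1cc(O)c(Cl)c(O)c1 | starting material
2 | 4‑chloro‑3‑hydroxy‑5‑methoxybenzoic acid | COc1cc(C(=O)O)cc(O)c1Cl | intermediate
3 | potassium 6‑carboxy‑3‑chloro‑4‑hydroxy‑2‑methoxyphenyl sulfate | COc1c(Cl)c(O)cc(C(=O)O)c1OS(=O)(=O)[O-].[K+] | intermediate (not isolated)
4 | 4‑chloro‑2,5‑dihydroxy‑3‑methoxybenzoic acid | COc1c(O)c(C(=O)O)cc(O)c1Cl | intermediate (not isolated)
5 | methyl 4‑chloro‑2,5‑dihydroxy‑3‑methoxybenzoate | COC(=O)c1cc(O)c(Cl)c(OC)c1O | intermediate
6 | methyl 5‑[(tert‑butyldimethylsilyl)oxy]‑4‑chloro‑2‑hydroxy‑3‑methoxybenzoate | COC(=O)c1cc(O[Si](C)(C)C(C)(C)C)c(Cl)c(OC)c1O | intermediate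
7 | vinyl acetate (ethenyl acetate) | CC(=O)OC=C | starting material
8 | methyl 5‑[(tert‑butyldimethylsilyl)oxy]‑4‑chloro‑2‑(ethenyloxy)‑3‑methoxybenzoate | COC(=O)c1cc(O[Si](C)(C)C(C)(C)C)c(Cl)c(OC)c1OC=C | intermediate
9 | methyl 5‑[(tert‑butyldimethylsilyl)oxy]‑4‑chloro‑2‑(1,2‑dibromoethoxy)‑3‑methoxybenzoate (racemic) | COC(=O)c1cc(O[Si](C)(C)C(C)(C)C)c(Cl)c(OC)c1OC(Br)CBr | intermediate (not isolated)
10 | methyl 2‑{[(Z)‑2‑bromoethenyl]oxy}‑5‑[(tert‑butyldimethylsilyl)oxy]‑4‑chloro‑3‑methoxybenzoate | COC(=O)c1cc(O[Si](C)(C)C(C)(C)C)c(Cl)c(OC)c1O/C=C\Br | intermediate (not isolated)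
11 | methyl 5‑[(tert‑butyldimethylsilyl)oxy]‑4‑chloro‑2‑(ethynyloxy)‑3‑methoxybenzoate | COC(=O)c1cc(O[Si](C)(C)C(C)(C)C)c(Cl)c(OC)c1OC#C | intermediate
12 | tert‑butyl ethyl malonate (1‑tert‑butyl 3‑ethyl propanedioate) | CCOC(=O)CC(=O)OC(C)(C)C | starting material
13 | diketene (4‑methylideneoxetan‑2‑one) | C=C1CC(=O)O1 | starting material
14 | 1‑tert‑butyl 3‑ethyl 2‑(3‑oxobutanoyl)propanedioate (present as its sodium enolate; racemic and enolisable) | CCOC(=O)C(C(=O)CC(C)=O)C(=O)OC(C)(C)C | intermediate (not isolated)
15 | tert‑butyl 4‑hydroxy‑6‑methyl‑2‑oxo‑2H‑pyran‑3‑carboxylate | CC1=CC(O)=C(C(=O)OC(C)(C)C)C(=O)O1 | intermediate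
16 | tert‑butyl 6‑methyl‑2‑oxo‑4‑(pivaloyloxy)‑2H‑pyran‑3‑carboxylate | CC1=CC(OC(=O)C(C)(C)C)=C(C(=O)OC(C)(C)C)C(=O)O1 | intermediate
17 | tert‑butyl 5‑{4‑[(tert‑butyldimethylsilyl)oxy]‑3‑chloro‑2‑methoxy‑6‑(methoxycarbonyl)phenoxy}‑1‑methyl‑3‑oxo‑8‑(pivaloyloxy)‑2‑oxabicyclo[2.2.2]octa‑5,7‑diene‑4‑carboxylate (racemic, one enantiomer drawn; the bicycle allows only this relative configuration of the bridgeheads) | C[C@@]12OC(=O)[C@@](C(=O)OC(C)(C)C)(C(OC(=O)C(C)(C)C)=C1)C(Oc1c(OC)c(Cl)c(O[Si](C)(C)C(C)(C)C)cc1C(=O)OC)=C2 | intermediate (not isolated)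
18 | tert‑butyl 2‑{4‑[(tert‑butyldimethylsilyl)oxy]‑3‑chloro‑2‑methoxy‑6‑(methoxycarbonyl)phenoxy}‑4‑methyl‑6‑(pivaloyloxy)benzoate | COC(=O)c1cc(O[Si](C)(C)C(C)(C)C)c(Cl)c(OC)c1Oc1cc(C)cc(OC(=O)C(C)(C)C)c1C(=O)OC(C)(C)C | intermediate
19 | tert‑butyl 2‑[3‑chloro‑4‑hydroxy‑2‑methoxy‑6‑(methoxycarbonyl)phenoxy]‑6‑hydroxy‑4‑methylbenzoate | COC(=O)c1cc(O)c(Cl)c(OC)c1Oc1cc(C)cc(O)c1C(=O)OC(C)(C)C | intermediate
20 | 2‑[3‑chloro‑4‑hydroxy‑2‑methoxy‑6‑(methoxycarbonyl)phenoxy]‑6‑hydroxy‑4‑methylbenzoic acid | COC(=O)c1cc(O)c(Cl)c(OC)c1Oc1cc(C)cc(O)c1C(=O)O | target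

## Step count and least certain steps

Total: 10 steps. Longest linear sequence: 8 steps (steps 1, 2, 3, 4, 5, 8, 9, 10); steps 6 and 7 form the second branch.

Step 8 (key step). The cycloaddition may be slower than thermal loss of the alkynyl ether. The pyrone carbon that must bond first carries a methyl group, C3 is crowded, and an aryloxy group is only a moderate donor. Sigmatropic shift of the alkynyl group onto a substituted ortho carbon, hydration or oligomerisation could then consume 11 before it adds. Addition in the reverse orientation is less likely. The fallback leaves the cycloaddition and forms the ether by Ullmann condensation; it sets out from 5 and comes back at 20.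
- 5 is protected with MOMCl/iPr2NEt as methyl 4‑chloro‑2‑hydroxy‑3‑methoxy‑5‑(methoxymethoxy)benzoate F1. An acetal is used here because a silyl ether would not survive carbonate in hot DMF.
- F1 is condensed with 2‑bromo‑6‑methoxy‑4‑methylbenzoic acid F2 using Cu powder, CuI and K2CO3 in DMF/pyridine at 120 °C, where the ortho carboxylate assists displacement of bromide. F2 is obtained from commercial 3‑bromo‑5‑methylanisole by lithiation between bromine and methoxy with LiN(iPr)2 at −78 °C and carboxylation with CO2.
- The product is 2‑[3‑chloro‑2‑methoxy‑6‑(methoxycarbonyl)‑4‑(methoxymethoxy)phenoxy]‑6‑methoxy‑4‑methylbenzoic acid F3. BCl3 in CH2Cl2 (−78 → 0 °C) then removes the methoxymethyl group and, by chelation to the neighbouring carboxyl, the B2 methyl ether, while the A3 methyl ether has no carbonyl neighbour and should stay, which gives 20.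

Step 5. The ortho ester may take part in ionisation of the α‑bromo ether 9 (closure onto the carbonyl oxygen with loss of the ester methyl). Any E isomer of 10 would have to undergo a slow syn elimination, and the alkynyl ether may be hydrated during isolation. The fallback avoids the α‑bromo ether and delivers only the Z isomer; it sets out from 6 and comes back at 10.
- 6 is formylated (HCO2H/Ac2O, pyridine, 0 °C) to methyl 5‑[(tert‑butyldimethylsilyl)oxy]‑4‑chloro‑2‑(formyloxy)‑3‑methoxybenzoate F4.
- Ramirez dibromo-olefination of the formate (CBr4, PPh3, CH2Cl2) gives methyl 5‑[(tert‑butyldimethylsilyl)oxy]‑4‑chloro‑2‑[(2,2‑dibromoethenyl)oxy]‑3‑methoxybenzoate F5.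
- Pd(PPh3)4-catalysed hydrogenolysis with Bu3SnH removes the bromine trans to the aryloxy group and gives 10, which is treated with KN(SiMe3)2 as in the second half of step 5.

Step 4. Vinyl transfer to a hindered, chelated phenol may be slow, and O‑acetylation by 7 may compete. The fallback makes the O–C bond by substitution and forms the double bond afterwards; it sets out from 6 and comes back at 8.
- Mitsunobu etherification of 6 with 2‑(phenylselanyl)ethanol (PPh3, DIAD, THF) gives methyl 5‑[(tert‑butyldimethylsilyl)oxy]‑4‑chloro‑3‑methoxy‑2‑[2‑(phenylselanyl)ethoxy]benzoate F6.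
- NaIO4 (NaHCO3, MeOH/H2O) oxidises it to the selenoxide methyl 2‑[2‑(benzeneseleninyl)ethoxy]‑5‑[(tert‑butyldimethylsilyl)oxy]‑4‑chloro‑3‑methoxybenzoate F7.
- Syn elimination in toluene with iPr2NH at 90 °C gives 8.

Step 2. Conversion in the persulfate oxidation may be low, with over-oxidation to quinonoid and polymeric material, some attack ortho to the phenoxide, and incomplete cleavage of the sulfate. The fallback uses radical oxidation to a quinone and reduction; it sets out from 2 and comes back at 5.
- Fischer esterification of 2 (MeOH, H2SO4) gives methyl 4‑chloro‑3‑hydroxy‑5‑methoxybenzoate F8.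
- Teuber oxidation with (KSO3)2NO (KH2PO4 buffer, acetone/H2O) converts the phenol, through its free para position, into methyl 4‑chloro‑5‑methoxy‑3,6‑dioxocyclohexa‑1,4‑diene‑1‑carboxylate F9.
- Reduction with Na2S2O4 in the work-up gives 5.

## Further compounds

F1 | step 8 | methyl 4‑chloro‑2‑hydroxy‑3‑methoxy‑5‑(methoxymethoxy)benzoate | COC(=O)c1cc(OCOC)c(Cl)c(OC)c1O
F2 | step 8 | 2‑bromo‑6‑methoxy‑4‑methylbenzoic acid | COc1cc(C)cc(Br)c1C(=O)O
F3 | step 8 | 2‑[3‑chloro‑2‑methoxy‑6‑(methoxycarbonyl)‑4‑(methoxymethoxy)phenoxy]‑6‑methoxy‑4‑methylbenzoic acid | COC(=O)c1cc(OCOC)c(Cl)c(OC)c1Oc1cc(C)cc(OC)c1C(=O)O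
F4 | step 5 | methyl 5‑[(tert‑butyldimethylsilyl)oxy]‑4‑chloro‑2‑(formyloxy)‑3‑methoxybenzoate | COC(=O)c1cc(O[Si](C)(C)C(C)(C)C)c(Cl)c(OC)c1OC=O
F5 | step 5 | methyl 5‑[(tert‑butyldimethylsilyl)oxy]‑4‑chloro‑2‑[(2,2‑dibromoethenyl)oxy]‑3‑methoxybenzoate | COC(=O)c1cc(O[Si](C)(C)C(C)(C)C)c(Cl)c(OC)c1OC=C(Br)Br
F6 | step 4 | methyl 5‑[(tert‑butyldimethylsilyl)oxy]‑4‑chloro‑3‑methoxy‑2‑[2‑(phenylselanyl)ethoxy]benzoate | COC(=O)c1cc(O[Si](C)(C)C(C)(C)C)c(Cl)c(OC)c1OCC[Se]c1ccccc1
F7 | step 4 | methyl 2‑[2‑(benzeneseleninyl)ethoxy]‑5‑[(tert‑butyldimethylsilyl)oxy]‑4‑chloro‑3‑methoxybenzoate (racemic at selenium) | COC(=O)c1cc(O[Si](C)(C)C(C)(C)C)c(Cl)c(OC)c1OCC[Se](=O)c1ccccc1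
F8 | step 2 | methyl 4‑chloro‑3‑hydroxy‑5‑methoxybenzoate | COC(=O)c1cc(O)c(Cl)c(OC)c1
F9 | step 2 | methyl 4‑chloro‑5‑methoxy‑3,6‑dioxocyclohexa‑1,4‑diene‑1‑carboxylate | COC(=O)C1=CC(=O)C(Cl)=C(OC)C1=O
A1 | alternative 1 | methyl 2‑[2‑(tert‑butyldimethylsilyloxymethyl)‑3‑hydroxy‑5‑methylphenoxy]‑4‑chloro‑3‑methoxy‑5‑(methoxymethoxy)benzoate | COC(=O)c1cc(OCOC)c(Cl)c(OC)c1Oc1cc(C)cc(O)c1CO[Si](C)(C)C(C)(C)C
A2 | alternative 1 | 3‑methylcyclobut‑2‑en‑1‑one | CC1=CC(=O)C1
A3 | alternative 1 | methyl 2‑{[3‑(tert‑butyldimethylsilyloxy)prop‑1‑yn‑1‑yl]oxy}‑4‑chloro‑3‑methoxy‑5‑(methoxymethoxy)benzoate | COC(=O)c1cc(OCOC)c(Cl)c(OC)c1OC#CCO[Si](C)(C)C(C)(C)C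
A4 | alternative 2 | tert‑butyl 2‑[3‑chloro‑4‑hydroxy‑2‑methoxy‑6‑(methoxycarbonyl)phenoxy]‑6‑(methoxymethoxy)‑4‑methylbenzoate | COC(=O)c1cc(O)c(Cl)c(OC)c1Oc1cc(C)cc(OCOC)c1C(=O)OC(C)(C)C
A5 | alternative 2 | tert‑butyl 2‑{[(1Z,3E)‑3‑chloro‑2,4‑dimethoxy‑4‑(trimethylsilyloxy)buta‑1,3‑dien‑1‑yl]oxy}‑6‑(methoxymethoxy)‑4‑methylbenzoate | COCOc1cc(C)cc(O/C=C(OC)/C(Cl)=C(/OC)O[Si](C)(C)C)c1C(=O)OC(C)(C)C
A6 | alternative 2 | methyl (E)‑3‑nitroacrylate | COC(=O)/C=C/[N+](=O)[O-]
A7 | alternative 3 | 2‑[3‑chloro‑2‑methoxy‑6‑(methoxycarbonyl)‑4‑(methoxymethoxy)phenoxy]‑6‑(methoxymethoxy)‑4‑methylbenzoic acid | COC(=O)c1cc(OCOC)c(Cl)c(OC)c1Oc1cc(C)cc(OCOC)c1C(=O)O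
A8 | alternative 3 | 3‑(methoxymethoxy)‑5‑methyl‑2‑(trimethylsilyl)phenyl trifluoromethanesulfonate | COCOc1cc(C)cc(OS(=O)(=O)C(F)(F)F)c1[Si](C)(C)C
A9 | alternative 3 | potassium 3‑chloro‑2‑methoxy‑6‑(methoxycarbonyl)‑4‑(methoxymethoxy)phenolate | COC(=O)c1cc(OCOC)c(Cl)c(OC)c1[O-].[K+]
A10 | alternative 3 | 3‑(methoxymethoxy)‑5‑methylbenzyne | COCOC1=CC(C)=CC#C1
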